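Ring A is read as a cyclohexene retron (gibberellane numbering): its carbons map onto a diene C2=C3–C4=C5 and a dienophile C10=C1 that are already linked through the three-atom tether C6–C8–C9 of ring B. One thermal intramolecular Diels–Alder reaction of a trienal built on a preformed bicyclo[3.2.1]octane (rings C and D) should therefore close rings A and B together, create the quaternary C10 and the C5 and C2 centres, and funnel the labile C6 centre. The precursor carries a 1-silyloxy-3-carbomethoxy diene on the C8 side chain and a 2-substituted acrolein on C9; the diene ester later directs C4 methylation and becomes the lactone carbonyl.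

Key step: step 12

Remark: atoms carry gibberellane numbers (ring A C1–C5 and C10; ring B C5, C6, C8, C9, C10; ring C C8, C9, C11–C14; ring D C8, C13–C16; C7 is the carboxyl carbon on C6, C18 the methyl and C19 the lactone carbonyl on C4, C20 the lactone CH2 on C10). β is the face of H-5 and H-9, α the face of the lactone bridge. The target, 2β,13,20-trihydroxygibberell-16-ene-7,19-dioic acid 19,20-lactone in this convention, is called the target acid below. C6 in compounds 15–19 is an epimer mixture that becomes configurationally labile once the diene is in place.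

Step 1
Reactants: 1 4-[(tert-butyldimethylsilyl)oxy]butanal; 2 but-3-en-2-one
Product: 4 (4S)-4-[2-(tert-butyldimethylsilyloxy)ethyl]cyclohex-2-en-1-one, via keto aldehyde 3 (not isolated)
Conditions: (S)-2-[methoxy(diphenyl)methyl]pyrrolidine (5 mol %), ethyl 3,4-dihydroxybenzoate (20 mol %), neat, 4 °C; then LiOH (0.1 equiv), i-PrOH, 23 °C
Reagents that add atoms: none
Why: Enamine-catalysed asymmetric Michael addition to the enone followed by intramolecular aldol condensation (organocatalytic Robinson-type annulation); the (S)-catalyst shields one face of the E-enamine, so C9 should form with S configuration, and mild base closes the ring before the α-centre epimerises.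

Step 2
Reactants: 4 (4S)-4-[2-(tert-butyldimethylsilyloxy)ethyl]cyclohex-2-en-1-one; 5 1-(tert-butyldimethylsilyloxy)-1-methoxyethene
Product: 6 methyl 2-{trans-3-(tert-butyldimethylsilyloxy)-6-[2-(tert-butyldimethylsilyloxy)ethyl]cyclohex-2-en-1-yl}acetate
Conditions: TBSOTf (5 mol %), CH2Cl2, −78 °C
Reagents that add atoms: none
Why: Mukaiyama–Michael addition with silyl transfer; the ketene silyl acetal should attack C8 anti to the C9 side chain and the enolate is trapped as the silyl enol ether, the new C8 centre being only temporary.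

Step 3
Reactants: 6 methyl 2-{trans-3-(tert-butyldimethylsilyloxy)-6-[2-(tert-butyldimethylsilyloxy)ethyl]cyclohex-2-en-1-yl}acetate
Product: 7 methyl 2-{(6S)-6-[2-(tert-butyldimethylsilyloxy)ethyl]-3-oxocyclohex-1-en-1-yl}acetate
Conditions: Pd(OAc)2 (10 mol %), O2 (1 atm), DMSO, 40 °C
Reagents that add atoms: none
Why: Saegusa–Ito oxidation; the palladium enolate at C14 undergoes β-hydride elimination towards C8–H, which returns the ring enone with the acetate arm on C8 and erases the temporary C8 centre.

Step 4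
Reactants: 7 methyl 2-{(6S)-6-[2-(tert-butyldimethylsilyloxy)ethyl]-3-oxocyclohex-1-en-1-yl}acetate; 8 tributyl(propa-1,2-dienyl)stannane
Product: 9 methyl 2-{2-[2-(tert-butyldimethylsilyloxy)ethyl]-5-oxo-1-(prop-2-yn-1-yl)cyclohexyl}acetate (propargyl trans to the C9 side chain)
Conditions: TiCl4 (1.1 equiv), CH2Cl2, −78 °C; aq. NaHCO3
Reagents that add atoms: none
Why: Lewis acid-promoted conjugate propargylation (SE2′ attack of the allenylstannane, Hosomi–Sakurai type); the nucleophile should enter C8 anti to the pseudoaxial C9 side chain, so C15 ends up trans and the acetate arm C6 cis to that chain, which is the natural C8 configuration.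

Step 5
Reactants: 9 methyl 2-{2-[2-(tert-butyldimethylsilyloxy)ethyl]-5-oxo-1-(prop-2-yn-1-yl)cyclohexyl}acetate
Product: 10 methyl 2-{2-[2-(tert-butyldimethylsilyloxy)ethyl]-5-hydroxy-6-methylidenebicyclo[3.2.1]octan-1-yl}acetate
Conditions: SmI2 (2.5 equiv), HMPA, t-BuOH (2 equiv), THF, 0 to 23 °C
Reagents that add atoms: none
Why: Reductive ketyl–alkyne cyclisation; the samarium ketyl at C13 adds 5-exo-dig to C16 of the axial propargyl group and the vinyl radical is reduced and protonated, giving ring D with the bridgehead alcohol and the exocyclic methylene, the C13 configuration being dictated by the bridge from C8.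

Step 6
Reactants: 11 2,2-dimethoxyacetaldehyde (60% aqueous solution); 12 methyl acrylate
Product: 13 methyl 3-hydroxy-4,4-dimethoxy-2-methylidenebutanoate (racemic)
Conditions: DABCO (0.5 equiv), 1,4-dioxane–H2O (1:1), 23 °C
Reagents that add atoms: none
Why: Morita–Baylis–Hillman reaction, which water accelerates; the racemic carbinol centre is lost in the next step.

Step 7
Reactants: 13 methyl 3-hydroxy-4,4-dimethoxy-2-methylidenebutanoate
Product: 14 methyl (2Z)-2-(bromomethyl)-4,4-dimethoxybut-2-enoate
Conditions: NBS, Me2S, CH2Cl2, 0 to 23 °C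
Reagents that add atoms: N-bromosuccinimide, O=C1CCC(=O)N1Br
Why: Allylic bromination with transposition (SN2′ displacement of the alkoxysulfonium by bromide) under neutral conditions that spare the acetal; it should give the more stable alkene with the acetal carbon cis to CH2Br.

Step 8
Reactants: 10 methyl 2-{2-[2-(tert-butyldimethylsilyloxy)ethyl]-5-hydroxy-6-methylidenebicyclo[3.2.1]octan-1-yl}acetate; 14 methyl (2Z)-2-(bromomethyl)-4,4-dimethoxybut-2-enoate
Product: 15 dimethyl (4E)-4-(2,2-dimethoxyethylidene)-2-{2-[2-(tert-butyldimethylsilyloxy)ethyl]-5-hydroxy-6-methylidenebicyclo[3.2.1]octan-1-yl}pentanedioate (C6 epimers)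
Conditions: LiN(i-Pr)2 (2.2 equiv), THF, −78 °C; then 14, DMPU, −78 to −20 °C
Reagents that add atoms: none
Why: Ester enolate alkylation (dianion with the tertiary alkoxide) at the unhindered primary allylic bromide by SN2, the β-carbon of 14 being shielded by the acetal; C6 forms as an epimer mixture that step 12 corrects.

Step 9
Reactants: 15 dimethyl (4E)-4-(2,2-dimethoxyethylidene)-2-{2-[2-(tert-butyldimethylsilyloxy)ethyl]-5-hydroxy-6-methylidenebicyclo[3.2.1]octan-1-yl}pentanedioate
Product: 16 dimethyl (4E)-2-[5-hydroxy-2-(2-hydroxyethyl)-6-methylidenebicyclo[3.2.1]octan-1-yl]-4-(2-oxoethylidene)pentanedioate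
Conditions: AcOH–THF–H2O (3:1:1), 35 °C
Reagents that add atoms: water, O
Why: Acid hydrolysis that cleaves the primary silyl ether and the α,β-unsaturated dimethyl acetal while leaving the tertiary allylic alcohol and the exocyclic alkene untouched.

Step 10
Reactants: 16 dimethyl (4E)-2-[5-hydroxy-2-(2-hydroxyethyl)-6-methylidenebicyclo[3.2.1]octan-1-yl]-4-(2-oxoethylidene)pentanedioate
Product: 17 dimethyl (4E)-2-[5-hydroxy-6-methylidene-2-(2-oxoethyl)bicyclo[3.2.1]octan-1-yl]-4-(2-oxoethylidene)pentanedioate
Conditions: Dess–Martin periodinane, NaHCO3, CH2Cl2, 0 to 23 °C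
Reagents that add atoms: none
Why: Dess–Martin oxidation of the only primary alcohol; the tertiary alcohol cannot be oxidised and the buffer protects the enal.

Step 11
Reactants: 17 dimethyl (4E)-2-[5-hydroxy-6-methylidene-2-(2-oxoethyl)bicyclo[3.2.1]octan-1-yl]-4-(2-oxoethylidene)pentanedioate
Product: 18 dimethyl (4E)-2-[5-hydroxy-6-methylidene-2-(3-oxoprop-1-en-2-yl)bicyclo[3.2.1]octan-1-yl]-4-(2-oxoethylidene)pentanedioate
Conditions: (CH2=NMe2)I, Et3N, CH2Cl2, 23 °C
Reagents that add atoms: Eschenmoser's salt (N,N-dimethylmethyleneiminium iodide), C=[N+](C)C.[I-]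
Why: α-Methylenation by Mannich reaction of the saturated aldehyde and β-elimination of dimethylamine; the conjugated aldehyde has no enolisable α-hydrogen and should react far more slowly through its γ-position.

Step 12
Reactants: 18 dimethyl (4E)-2-[5-hydroxy-6-methylidene-2-(3-oxoprop-1-en-2-yl)bicyclo[3.2.1]octan-1-yl]-4-(2-oxoethylidene)pentanedioate
Product: 20 Diels–Alder adduct (Δ3-ene; 4-CO2Me; 2α-OTBS; 10α-CHO; 5β-H; 6β-CO2Me; 13-OTBS; 16-methylidene), via silyl dienol ether 19 (not isolated)
Conditions: TBSOTf (2.3 equiv), Et3N (5 equiv), CH2Cl2, −78 to 0 °C; then toluene, BHT (cat.), 110 °C, sealed tube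
Reagents that add atoms: tert-butyldimethylsilyl trifluoromethanesulfonate, CC(C)(C)[Si](C)(C)OS(=O)(=O)C(F)(F)F
Why: TBSOTf/Et3N turns the γ-enolisable enal into the 1-silyloxy-3-carbomethoxy diene 19 (E enol ether, C6 outside) and silylates the 13-hydroxyl, and heating triggers a concerted suprafacial [4+2] cycloaddition with the tethered 2-substituted acrolein, that is a type 1 intramolecular Diels–Alder reaction of a 1,3,8-nonatriene, the standard thermal entry to hydrindanes. Ring B closes through C5–C10 as the five-membered ring spanned by the tether C6–C8–C9 (fused mode, the bridged alternative being geometrically out of reach), and ring A closes as the new cyclohexene through C5–C10 and C1–C2, so the tether and not the donor/acceptor pattern fixes the regiochemistry. The formyl group on C10 should lie endo under the diene (Alder rule), which places the tether exo and gives the trans A/B fusion, and the dienophile should react on the face where C1 is syn to H-9 and away from the C11 methylene of ring C, which sets C10 (C20 α) and C5 (H β) relative to C8 and C9. The E enol ether and the endo geometry place the silyloxy group at C2 on the α face, cis to C20. C6 is a glutaconate-type CH that epimerises under Et3N, and because allylic 1,3-strain with the C4 ester lets only the epimer with H-6 in the diene plane reach this transition state, both epimers should drain into the natural 6β-ester. The step needs cycloaddition to outrun polar Mukaiyama-type closure and needs endo and facial control; the amine-buffered, Lewis acid-free thermal conditions, the endo-directing formyl group and the cis B/C junction are what secure them.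

Step 13
Reactants: 20 Diels–Alder adduct
Product: 23 2-epi target acid methyl ester 2,13-bis(tert-butyldimethylsilyl) ether, via dilithium enolate alkoxide 21 (not isolated), via methylated lithium alkoxide 22 (not isolated)
Conditions: LiBH(s-Bu)3 (L-Selectride, 2.3 equiv), THF, −78 °C; then MeI (5 equiv), DMPU, −78 to 23 °C
Reagents that add atoms: iodomethane, CI
Why: Hydride reduces the aldehyde and adds 1,4 to the enoate, giving the C4 ester enolate regiospecifically without touching H-6 (conjugate reduction–alkylation); MeI should enter from the β face, anti to the axial C20 and C2 oxygen substituents, and the C20 alkoxide then closes the δ-lactone onto the now axial α-ester.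

Step 14
Reactants: 23 2-epi target acid methyl ester 2,13-bis(tert-butyldimethylsilyl) ether
Product: 24 2-epi target acid methyl ester (2α,13-diol)
Conditions: TBAF (4 equiv), THF, 23 to 45 °C
Reagents that add atoms: none
Why: Fluoride-mediated cleavage of the secondary and the tertiary silyl ether; lactone and methyl ester should survive.

Step 15
Reactants: 24 2-epi target acid methyl ester (2α,13-diol)
Product: 25 target acid methyl ester 2-O-(4-nitrobenzoate)
Conditions: 4-nitrobenzoic acid, PPh3, DIAD, toluene, 0 to 23 °C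
Reagents that add atoms: 4-nitrobenzoic acid, O=C(O)c1ccc(cc1)[N+](=O)[O-]
Why: Mitsunobu reaction; the axial 2α-alcohol is activated as the oxyphosphonium salt and displaced by carboxylate with inversion from the open β face to give the equatorial 2β-ester, while the tertiary alcohol cannot react.

Step 16
Reactants: 25 target acid methyl ester 2-O-(4-nitrobenzoate)
Product: 26 target acid (the target gibberellin)
Conditions: KOH (2 M aq.), MeOH, 60 °C; then HCl (1 M aq.) to pH 3, 23 °C
Reagents that add atoms: potassium hydroxide, [K+].[OH-]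
Why: Saponification of the nitrobenzoate and the hindered C7 methyl ester (the lactone opens reversibly), then acidification, which should reclose the 19,20-lactone; C6 keeps its thermodynamically preferred configuration.

Compound list
1 | 4-[(tert-butyldimethylsilyl)oxy]butanal | O=CCCCO[Si](C)(C)C(C)(C)C | starting material
2 | but-3-en-2-one | CC(=O)C=C | starting material
3 | (2S)-2-[2-(tert-butyldimethylsilyloxy)ethyl]-5-oxohexanal | O=C[C@H](CCO[Si](C)(C)C(C)(C)C)CCC(C)=O | intermediate
4 | (4S)-4-[2-(tert-butyldimethylsilyloxy)ethyl]cyclohex-2-en-1-one | O=C1C=C[C@H](CCO[Si](C)(C)C(C)(C)C)CC1 | intermediate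
5 | 1-(tert-butyldimethylsilyloxy)-1-methoxyethene | C=C(OC)O[Si](C)(C)C(C)(C)C | starting material
6 | methyl 2-{trans-3-(tert-butyldimethylsilyloxy)-6-[2-(tert-butyldimethylsilyloxy)ethyl]cyclohex-2-en-1-yl}acetate | CC(C)(C)[Si](C)(C)OC1=C[C@@H](CC(=O)OC)[C@H](CCO[Si](C)(C)C(C)(C)C)CC1 | intermediate
7 | methyl 2-{(6S)-6-[2-(tert-butyldimethylsilyloxy)ethyl]-3-oxocyclohex-1-en-1-yl}acetate | COC(=O)CC1=CC(=O)CC[C@H]1CCO[Si](C)(C)C(C)(C)C | intermediate
8 | tributyl(propa-1,2-dienyl)stannane | C=C=C[Sn](CCCC)(CCCC)CCCC | starting material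
9 | methyl 2-{2-[2-(tert-butyldimethylsilyloxy)ethyl]-5-oxo-1-(prop-2-yn-1-yl)cyclohexyl}acetate; propargyl trans to the C9 side chain | C#CC[C@]1(CC(=O)OC)CC(=O)CC[C@H]1CCO[Si](C)(C)C(C)(C)C | intermediate
10 | methyl 2-{2-[2-(tert-butyldimethylsilyloxy)ethyl]-5-hydroxy-6-methylidenebicyclo[3.2.1]octan-1-yl}acetate; C9 side chain anti to the C15–C16 bridge | C=C1C[C@]2(CC(=O)OC)C[C@@]1(O)CC[C@H]2CCO[Si](C)(C)C(C)(C)C | intermediate
11 | 2,2-dimethoxyacetaldehyde | COC(OC)C=O | starting material
12 | methyl acrylate | C=CC(=O)OC | starting material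
13 | methyl 3-hydroxy-4,4-dimethoxy-2-methylidenebutanoate (racemic) | COC(=O)C(=C)C(O)C(OC)OC | intermediate
14 | methyl (2Z)-2-(bromomethyl)-4,4-dimethoxybut-2-enoate | BrC/C(C(=O)OC)=C\C(OC)OC | intermediate
15 | dimethyl (4E)-4-(2,2-dimethoxyethylidene)-2-{2-[2-(tert-butyldimethylsilyloxy)ethyl]-5-hydroxy-6-methylidenebicyclo[3.2.1]octan-1-yl}pentanedioate; C6 epimers | C=C1C[C@]2(C(C(=O)OC)C/C(C(=O)OC)=C\C(OC)OC)C[C@@]1(O)CC[C@H]2CCO[Si](C)(C)C(C)(C)C | intermediate
16 | dimethyl (4E)-2-[5-hydroxy-2-(2-hydroxyethyl)-6-methylidenebicyclo[3.2.1]octan-1-yl]-4-(2-oxoethylidene)pentanedioate; C6 epimers | C=C1C[C@]2(C(C(=O)OC)C/C(C(=O)OC)=C\C=O)C[C@@]1(O)CC[C@H]2CCO | intermediate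
17 | dimethyl (4E)-2-[5-hydroxy-6-methylidene-2-(2-oxoethyl)bicyclo[3.2.1]octan-1-yl]-4-(2-oxoethylidene)pentanedioate; C6 epimers | C=C1C[C@]2(C(C(=O)OC)C/C(C(=O)OC)=C\C=O)C[C@@]1(O)CC[C@H]2CC=O | intermediate
18 | dimethyl (4E)-2-[5-hydroxy-6-methylidene-2-(3-oxoprop-1-en-2-yl)bicyclo[3.2.1]octan-1-yl]-4-(2-oxoethylidene)pentanedioate; C6 epimers | C=C1C[C@]2(C(C(=O)OC)C/C(C(=O)OC)=C\C=O)C[C@@]1(O)CC[C@H]2C(=C)C=O | intermediate
19 | silyl dienol ether: C8 chain CH(CO2Me)–CH=C(CO2Me)–CH=CH–OTBS (E enol ether; C6 cis to the C4 ester); 13-OTBS; 2-formylvinyl group on C9; C6 epimers | C=C1C[C@]2(C(C(=O)OC)/C=C(\C(=O)OC)/C=C/O[Si](C)(C)C(C)(C)C)C[C@@]1(O[Si](C)(C)C(C)(C)C)CC[C@H]2C(=C)C=O | intermediate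
20 | Diels–Alder adduct: gibberellane tetracycle with Δ3-ene; 4-CO2Me; 2α-OTBS; 10α-CHO (C20); 5β-H; 6β-CO2Me; 13-OTBS; 16-methylidene | C=C1C[C@]23C[C@@]1(O[Si](C)(C)C(C)(C)C)CC[C@H]2[C@]1(C=O)C[C@@H](O[Si](C)(C)C(C)(C)C)C=C(C(=O)OC)[C@H]1[C@@H]3C(=O)OC | intermediate
21 | dilithium salt: C19 ester enolate at C4 and C20 alkoxide | C=C1C[C@]23C[C@@]1(O[Si](C)(C)C(C)(C)C)CC[C@H]2[C@]1(C[O-])C[C@@H](O[Si](C)(C)C(C)(C)C)CC(=C([O-])OC)[C@H]1[C@@H]3C(=O)OC.[Li+].[Li+] | intermediate
22 | lithium C20 alkoxide of the 4β-methyl 4α-CO2Me diester | C=C1C[C@]23C[C@@]1(O[Si](C)(C)C(C)(C)C)CC[C@H]2[C@]1(C[O-])C[C@@H](O[Si](C)(C)C(C)(C)C)C[C@@](C)(C(=O)OC)[C@H]1[C@@H]3C(=O)OC.[Li+] | intermediate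
23 | 2-epi target acid methyl ester 2,13-bis(tert-butyldimethylsilyl) ether: 19,20-lactone; 4β-methyl; 2α-OTBS; 13-OTBS; 6β-CO2Me; 16-methylidene | C=C1C[C@]23C[C@@]1(O[Si](C)(C)C(C)(C)C)CC[C@H]2[C@]12COC(=O)[C@](C)(C[C@H](O[Si](C)(C)C(C)(C)C)C1)[C@H]2[C@@H]3C(=O)OC | intermediate
24 | 2-epi target acid methyl ester: 19,20-lactone; 2α-OH; 13-OH; 6β-CO2Me | C=C1C[C@]23C[C@@]1(O)CC[C@H]2[C@]12COC(=O)[C@](C)(C[C@H](O)C1)[C@H]2[C@@H]3C(=O)OC | intermediate
25 | target acid methyl ester 2-O-(4-nitrobenzoate): 19,20-lactone; 2β-(4-nitrobenzoyloxy); 13-OH; 6β-CO2Me | C=C1C[C@]23C[C@@]1(O)CC[C@H]2[C@]12COC(=O)[C@](C)(C[C@@H](OC(=O)c4ccc(cc4)[N+](=O)[O-])C1)[C@H]2[C@@H]3C(=O)OC | intermediate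
26 | target acid (the target gibberellin): 2β,13,20-trihydroxygibberell-16-ene-7,19-dioic acid 19,20-lactone | C=C1C[C@]23C[C@@]1(O)CC[C@H]2[C@]12COC(=O)[C@](C)(C[C@@H](O)C1)[C@H]2[C@@H]3C(=O)O | target

Total step count: 16. Longest linear sequence: 14 steps (steps 1–5 and 8–16).

Steps most likely to fail

Step 12. The cycloaddition may be outrun by stepwise Mukaiyama-type attack of the dienol ether (C5) on the enal (C1). Alternatively, C6 may epimerise too slowly, so that the mismatched epimer cyclises with poor facial and endo control. The fallback sets out from 18 and comes back at 24. Pivaloyl chloride, Et3N and DMAP should convert the γ-enolisable enal into the dienyl pivalate F1, a diene that tolerates a Lewis acid. Me2AlCl in CH2Cl2 at −78 to −20 °C then activates the C20 aldehyde for an endo-selective intramolecular Diels–Alder reaction at low temperature, giving the 2α-pivaloyloxy adduct F2. The reagents of step 13, with one more equivalent of hydride for the free 13-hydroxyl, turn F2 into the 2α-pivalate lactone F3. NaOMe in MeOH removes the pivalate and equilibrates any C6 epimer to the more stable 6β-ester, which after acidic work-up is diol 24.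

Step 4. Addition to the hindered β,β-disubstituted enone may stall or divert to 1,2-addition. The fallback sets out from 7 and comes back at 9. Hosomi–Sakurai allylation (allyltrimethylsilane, TiCl4, CH2Cl2, −78 °C), the most dependable way to a quaternary β-carbon, should give the allyl ketone F4 with the same facial sense. Ozonolysis (O3, CH2Cl2, −78 °C; PPh3) gives the aldehyde F5. Ohira–Bestmann homologation (dimethyl (1-diazo-2-oxopropyl)phosphonate, K2CO3, MeOH) then delivers alkyne 9.

Step 13. Possible failures are 1,2-reduction, proton transfer from H-6 to the C4 enolate with methylation at C6, or oxa-Michael addition of the C20 alkoxide. The fallback sets out from 20 and comes back at 24, separating the events. NaBH4 (MeOH, −20 °C) reduces only the aldehyde to the alcohol F6. RhCl(PPh3)3-catalysed 1,4-hydrosilylation with Et3SiH, which also silylates the C20 hydroxyl, gives the silyl ketene acetal F7. Fluoride-triggered methylation (tris(dimethylamino)sulfonium difluorotrimethylsilicate, MeI, THF, −78 °C) releases the enolate only in the presence of the electrophile and gives the 4β-methyl ester F8. TBAF as in step 14 removes all silyl groups, and the freed C20 alkoxide lactonises to 24.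

Further compounds
F1 | step 12 | dienyl pivalate (pivaloyloxy analogue of 19 with free 13-OH) | C=C1C[C@]2(C(C(=O)OC)/C=C(\C(=O)OC)/C=C/OC(=O)C(C)(C)C)C[C@@]1(O)CC[C@H]2C(=C)C=O
F2 | step 12 | Diels–Alder adduct with 2α-pivaloyloxy group and free 13-OH | C=C1C[C@]23C[C@@]1(O)CC[C@H]2[C@]1(C=O)C[C@@H](OC(=O)C(C)(C)C)C=C(C(=O)OC)[C@H]1[C@@H]3C(=O)OC
F3 | step 12 | 2-epi target acid methyl ester 2-O-pivalate (19,20-lactone; 2α-pivaloyloxy; 13-OH) | C=C1C[C@]23C[C@@]1(O)CC[C@H]2[C@]12COC(=O)[C@](C)(C[C@H](OC(=O)C(C)(C)C)C1)[C@H]2[C@@H]3C(=O)OC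
F4 | step 4 | methyl 2-{1-allyl-2-[2-(tert-butyldimethylsilyloxy)ethyl]-5-oxocyclohexyl}acetate (allyl trans to the C9 side chain) | C=CC[C@]1(CC(=O)OC)CC(=O)CC[C@H]1CCO[Si](C)(C)C(C)(C)C
F5 | step 4 | methyl 2-{2-[2-(tert-butyldimethylsilyloxy)ethyl]-5-oxo-1-(2-oxoethyl)cyclohexyl}acetate | O=CC[C@]1(CC(=O)OC)CC(=O)CC[C@H]1CCO[Si](C)(C)C(C)(C)C
F6 | step 13 | C20 alcohol of adduct 20 | C=C1C[C@]23C[C@@]1(O[Si](C)(C)C(C)(C)C)CC[C@H]2[C@]1(CO)C[C@@H](O[Si](C)(C)C(C)(C)C)C=C(C(=O)OC)[C@H]1[C@@H]3C(=O)OC
F7 | step 13 | C4 silyl ketene acetal with C20 triethylsilyl ether | C=C1C[C@]23C[C@@]1(O[Si](C)(C)C(C)(C)C)CC[C@H]2[C@]1(CO[Si](CC)(CC)CC)C[C@@H](O[Si](C)(C)C(C)(C)C)CC(=C(OC)O[Si](CC)(CC)CC)[C@H]1[C@@H]3C(=O)OC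
F8 | step 13 | 4β-methyl 4α-CO2Me diester with C20 triethylsilyl ether | C=C1C[C@]23C[C@@]1(O[Si](C)(C)C(C)(C)C)CC[C@H]2[C@]1(CO[Si](CC)(CC)CC)C[C@@H](O[Si](C)(C)C(C)(C)C)C[C@@](C)(C(=O)OC)[C@H]1[C@@H]3C(=O)OC
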